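The catalyst cannot be where the starting material goes: its charge of 4.0 mM is far less than the 2.0 M of starting material, a share of 0.200%. So I froze one sum, starting material plus target, at the charge, and the last zeta row gave 98.6% for it, under a scatter of 1 percentage point per reading.

| flask | starting material | partner | scavenger | precatalyst | temperature | remark | time |
|---|---|---|---|---|---|---|---|
| gamma | 2 M | 0.60 M | 1 M | 4 mM | 20 °C | run made earlier |  |
| zeta | 2 M | 0.60 M | 1 M | 4 mM | 35 °C | run made earlier |  |
| Thursday's | 2.0 M | 1.20 M | 1.00 M | 4.0 mM | 25 °C |  | 1.0 h |
| Sunday's | 2.0 M | 1.20 M | 1.00 M | 4.0 mM | 35 °C |  | 1.0 h |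
| Friday's | 2.0 M | 1.20 M | 1.00 M | 4.0 mM | 45 °C |  | 1.0 h |

| run | time / min | starting material / % | catalyst intermediate A / % | catalyst intermediate D / % | target / % | catalyst intermediate C / % |
|---|---|---|---|---|---|---|
| gamma | 10.0 | 100.9 | 0 | 0 | 0 | 0 |
| gamma | 25.0 | 99.9 | 0 | 0 | 2.3 | 0 |
| gamma | 50.0 | 98.9 | 1.5 | 0.7 | 0 | 0 |
| gamma | 80.0 | 96.7 | 0 | 0 | 3.5 | 0 |
| zeta | 6.00 | 98.9 | 0 | 0 | 0.8 | 0 |
| zeta | 15.0 | 97.4 | 0.8 | 1.0 | 2.5 | 1.7 |
| zeta | 30.0 | 94.7 | 0 | 0.1 | 5.0 | 0 |
| zeta | 50.0 | 84.6 | 0 | 0 | 14.0 | 0.2 |

(readings scatter by 1 percentage point)

1. which of these there is most of at the end, counted by the starting material in it, Thursday's (starting material / target / catalyst intermediate D / catalyst intermediate A / catalyst intermediate C)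
2. which of these there is most of at the end, counted by the starting material in it, Sunday's (starting material / target / catalyst intermediate D / catalyst intermediate A / catalyst intermediate C)
3. which of these there is most of at the end, counted by the starting material in it, Friday's (starting material / target / catalyst intermediate D / catalyst intermediate A / catalyst intermediate C)
4. final amount of the leader among these, as a percentage of the starting material charged, in Thursday's
5. final amount of the leader among these, as a percentage of the starting material charged, in Sunday's
6. final amount of the leader among these, as a percentage of the starting material charged, in Friday's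

- the analysis behind the earlier runs scatters by 1 percentage point, standard deviation

I then kept the books in partner, the limiting reagent if one partner makes one target. I assumed that, since the earlier runs did not read partner. The catalyst entry was small, its charge being 0.333% of the 1.20 M of partner. That left two entries: partner spent into target and partner still free. Hence the partner charged over the starting material charged, 60.0%, is the ceiling, and target equals the ceiling times the share of partner spent. With this ceiling, target passes starting material once 83.3% of the partner is spent.

For that share I took the rate as first order in partner, so that the share spent at a given time and temperature does not depend on the charge and the zeta run could stand in for Sunday's flask. The zeta run had spent 46.7% of its partner at 50.0 min. Continued at its last slope, that gave Sunday's flask 61.7% at 1.0 h, less than the crossing. So I wrote target 37.0% and starting material 63.0%.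

The early slopes of the zeta and gamma runs differed by a factor of 3.81, which scaled to the gap between 25 °C and 35 °C is 2.44. Thursday's hour was therefore worth 24.6 min on the zeta run's early slope, giving target 8.20% and starting material 91.8%. Friday's hour was worth 2.44 h at 35 °C, yet the last slope would finish the partner left in Sunday's flask within 25.6 min more. So I put Friday's target at the ceiling.

The forecast gave starting material at 88% for Thursday's, starting material at 58% for Sunday's and target at 55% for Friday's, where “the reaction likely nears the partner limit”, and it stood lower than my figures on Thursday's, on Sunday's and on Friday's.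

The flasks gave starting material at 90.6% on Thursday's, starting material at 57.7% on Sunday's and target at 59.8% on Friday's.

    catalyst intermediate C → catalyst intermediate D (k = 16.0 min⁻¹, Ea = 82.0 kJ mol⁻¹)
    starting material + free catalyst → catalyst intermediate A (k = 1300 M⁻¹ min⁻¹, Ea = 51.0 kJ mol⁻¹)
    catalyst intermediate D → free catalyst + target (k = 20.0 min⁻¹, Ea = 73.0 kJ mol⁻¹)
    starting material + released group ⇌ idle adduct, settled at all times (K = 0.170 M⁻¹, ΔH = −83.0 kJ mol⁻¹)
    catalyst intermediate B ⇌ released group + catalyst intermediate C (K = 1.30 M, k = 2400 min⁻¹, Ea = 68.0 kJ mol⁻¹, ΔH = −39.0 kJ mol⁻¹)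
    scavenger + released group → scavenged by-product (k = 0.260 M⁻¹ min⁻¹, Ea = 51.0 kJ mol⁻¹)
    partner + catalyst intermediate A ⇌ catalyst intermediate B (K = 23.0 M⁻¹, k = 19.0 M⁻¹ min⁻¹, Ea = 63.0 kJ mol⁻¹, ΔH = −1.00 kJ mol⁻¹)
    partner + precatalyst → free catalyst + spent reagent (k = 0.00380 M⁻¹ min⁻¹, Ea = 78.0 kJ mol⁻¹)
    (constants at 25 °C)

Sunday's target stood at 69.8% of the ceiling with 30% of Sunday's partner left, short of the crossing. At 0.608 h in Sunday's flask, the forward step of partner with catalyst intermediate A used partner 840 times faster than the turning of partner and precatalyst did. The neighbour of Sunday's charged with 2.0 M of partner has a ceiling of 100%, which puts its crossing at half of its partner, and there target led at 71.0%, with 29% of that partner left.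

The data are simulated on assumed constants; the scatter is artificial.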